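The carbocycle of the tetrahydroquinolinone is cut at C4a–C5 and C7–C8, leaving a monocyclic 1-methoxy-4-pyridone and (E)-undec-2-enal. The key step exploits the vinylogous amide N1–C8a=C4a–C4=O of the pyridone ring: its only free ring carbon (future C4a) and the methyl group on the neighbouring carbon (future C8 on C8a) form a 1,3-C,C-dinucleophile. Under iminium catalysis C4a adds to the octyl-bearing β-carbon of the enal, which sets C5 as R, and the aldehyde carbon (C7) then condenses with the methyl group, closing the six-membered ring in the same flask. The pyridone comes from allomaltol in three steps; hydrogenation of C7=C8 completes the route.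

Key step: step 4

Assumption: allomaltol (5-hydroxy-2-methyl-4H-pyran-4-one) is taken as a commercial material, and the facial preference of the imidazolidinone catalyst is taken from its established model for β-alkyl enals.

Step 1
Reactants: 1 allomaltol (5-hydroxy-2-methyl-4H-pyran-4-one); 2 formaldehyde (37% aqueous)
Product: 3 3-hydroxy-2-(hydroxymethyl)-6-methyl-4H-pyran-4-one
Conditions: NaOH (1.1 equiv), H2O, rt; then HCl to pH 1
Reagents that add atoms: formaldehyde, C=O
Why: Aldol-type hydroxymethylation (Lederer–Manasse reaction): the enolate of the 5-hydroxy-4-pyranone is nucleophilic only at C6, the ring carbon next to the hydroxyl-bearing carbon, so formaldehyde should enter there alone.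

Step 2
Reactants: 3 3-hydroxy-2-(hydroxymethyl)-6-methyl-4H-pyran-4-one; 4 iodomethane
Product: 5 2-(hydroxymethyl)-3-methoxy-6-methyl-4H-pyran-4-one
Conditions: MeI (1.2 equiv), K2CO3, acetone, reflux
Reagents that add atoms: iodomethane, CI
Why: Williamson ether synthesis: K2CO3 deprotonates only the acidic enolic 3-hydroxyl (pKa about 9), so methylation should spare the primary alcohol.

Step 3
Reactants: 5 2-(hydroxymethyl)-3-methoxy-6-methyl-4H-pyran-4-one; 6 O-methylhydroxylamine hydrochloride
Product: 7 2-(hydroxymethyl)-1,3-dimethoxy-6-methylpyridin-4(1H)-one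
Conditions: MeONH2·HCl, NaOAc, EtOH/H2O 1:1, 80 °C
Reagents that add atoms: O-methylhydroxylamine hydrochloride, CON.Cl
Why: Pyranone-to-pyridone exchange (nucleophile addition, ring opening, ring closure): the alkoxyamine adds in conjugate fashion to C6, the ring opens to an enaminone and recloses with loss of water, as amines and hydroxylamine do with 3-alkoxy-4-pyranones.

Step 4
Reactants: 7 2-(hydroxymethyl)-1,3-dimethoxy-6-methylpyridin-4(1H)-one (1.2 equiv); 8 (E)-undec-2-enal (1.0 equiv)
Product: 10 (5R)-2-(hydroxymethyl)-1,3-dimethoxy-5-octyl-5,6-dihydroquinolin-4(1H)-one, via Michael-adduct aldehyde 9 (not isolated)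
Conditions: (2S,5S)-5-benzyl-2-tert-butyl-3-methylimidazolidin-4-one·TFA (second-generation MacMillan imidazolidinone, 20 mol %), CH2Cl2/i-PrOH 85:15, −20 °C to rt; then piperidine (30 mol %), AcOH (60 mol %), 4 Å MS, 45 °C, same flask
Reagents that add atoms: (E)-undec-2-enal, CCCCCCCC/C=C/C=O
Why: Proposed new method: the enal and the imidazolidinone salt form the (E)-iminium ion, C5 of 7 (the α-carbon of the vinylogous amide N1–C6=C5–C4=O and its only unsubstituted ring carbon) adds to the β-carbon in a Friedel–Crafts-type Michael addition, and hydrolysis releases aldehyde 9; piperidinium acetate then turns the aldehyde into an iminium ion that is attacked by the 6-methyl group through the methylene-enamine (anhydrobase) tautomer of the O-protonated pyridone, and β-elimination of the amine leaves the C7=C8 alkene. The closest known reactions are the iminium-catalysed Friedel–Crafts alkylation of pyrroles, indoles and anilines with enals and the amine-catalysed Michael–aldol-condensation [3+3] annulation of β-keto esters with enals, with the Knoevenagel-type condensation of 2-methylpyridinium and 2-methyl-4-pyranone methyl groups as the model for the second bond. The carbocycle closes in a 6-(enolendo)-exo-trig Mannich-type cyclisation. The configuration at C5 is set by the catalyst alone: its benzyl group covers one face of the iminium ion, and addition of an aryl-type nucleophile to the open face of a β-alkyl enal should give the R aldehyde with the (2S,5S) catalyst. The step needs C- over O-alkylation (the O-adduct is reversible), 1,4- over 1,2-addition (secured by the hindered iminium ion) and no racemic condensation-first path, which is why piperidine is added only after 8 is consumed; C3 and N1 of 7 carry methoxy groups, so C5 and the 6-methyl group are the only carbon nucleophiles.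

Step 5
Reactants: 10 (5R)-2-(hydroxymethyl)-1,3-dimethoxy-5-octyl-5,6-dihydroquinolin-4(1H)-one
Product: 11 (5R)-2-(hydroxymethyl)-1,3-dimethoxy-5-octyl-5,6,7,8-tetrahydroquinolin-4(1H)-one (CNP0118952.1)
Conditions: H2 (1 atm), RhCl(PPh3)3 (Wilkinson's catalyst, 5 mol %), toluene/EtOH 1:1, rt
Reagents that add atoms: none
Why: Homogeneous hydrogenation with Wilkinson's catalyst: the cis-disubstituted C7=C8 alkene is reduced while the N–O bond, the pyridone ring and the remote C5 stereocenter, which the catalyst has no path to epimerise, should stay untouched.

Compound list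
1 | allomaltol (5-hydroxy-2-methyl-4H-pyran-4-one) | Cc1cc(=O)c(O)co1 | starting material
2 | formaldehyde | C=O | starting material
3 | 3-hydroxy-2-(hydroxymethyl)-6-methyl-4H-pyran-4-one | Cc1cc(=O)c(O)c(CO)o1 | intermediate
4 | iodomethane | CI | starting material
5 | 2-(hydroxymethyl)-3-methoxy-6-methyl-4H-pyran-4-one | Cc1cc(=O)c(OC)c(CO)o1 | intermediate
6 | O-methylhydroxylamine hydrochloride | CON.Cl | starting material
7 | 2-(hydroxymethyl)-1,3-dimethoxy-6-methylpyridin-4(1H)-one | Cc1cc(=O)c(OC)c(CO)n1OC | intermediate
8 | (E)-undec-2-enal | CCCCCCCC/C=C/C=O | starting material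
9 | (3R)-3-[6-(hydroxymethyl)-1,5-dimethoxy-2-methyl-4-oxo-1,4-dihydropyridin-3-yl]undecanal | CCCCCCCC[C@H](CC=O)c1c(C)n(OC)c(CO)c(OC)c1=O | intermediate (not isolated)
10 | (5R)-2-(hydroxymethyl)-1,3-dimethoxy-5-octyl-5,6-dihydroquinolin-4(1H)-one | CCCCCCCC[C@@H]1CC=Cc2c1c(=O)c(OC)c(CO)n2OC | intermediate
11 | (5R)-2-(hydroxymethyl)-1,3-dimethoxy-5-octyl-5,6,7,8-tetrahydroquinolin-4(1H)-one | CCCCCCCC[C@@H]1CCCc2c1c(=O)c(OC)c(CO)n2OC | target

Total step count: 5. Longest linear sequence: 5 steps (1 → 3 → 5 → 7 → 10 → 11).

Steps most likely to fail

Step 4 (labelled step). The N-methoxypyridone may be too weak a π-nucleophile for the iminium ion, so that carbon–carbon bond formation stalls and reversible O-alkylation, dienamine self-condensation of the enal, or a racemic condensation-first path through the methyl group take over; the ring closure may also stop at the open aldehyde. The fallback sets out from 7, uses known chemistry only and returns at 10. Electrophilic iodination of 7 at its only free ring position (N-iodosuccinimide, MeCN, rt) should give 2-(hydroxymethyl)-5-iodo-1,3-dimethoxy-6-methylpyridin-4(1H)-one F1. Miyaura borylation (B2pin2, Pd(dppf)Cl2, KOAc, dioxane, 90 °C) should give 2-(hydroxymethyl)-1,3-dimethoxy-6-methyl-5-(4,4,5,5-tetramethyl-1,3,2-dioxaborolan-2-yl)pyridin-4(1H)-one F2. Hayashi–Miyaura asymmetric 1,4-addition of F2 to enal 8 ([RhCl(C2H4)2]2, chiral 2,5-diphenylbicyclo[2.2.2]octa-2,5-diene ligand in the antipode chosen for the R sense, KOH, dioxane/H2O, 50 °C) should give aldehyde 9 under ligand control. 9 is then closed to 10 by the piperidinium acetate condensation of step 4.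

Step 3. Ring opening and reclosure with the weakly basic alkoxyamine may be sluggish, with oxime ether formation at C4 or decay of the ring-opened enaminone competing. The fallback sets out from 5 and returns at 7. Hydroxylamine, the established partner for this exchange (NH2OH·HCl, NaOAc, EtOH/H2O, 70 °C), should give 1-hydroxy-2-(hydroxymethyl)-3-methoxy-6-methylpyridin-4(1H)-one F3. The acidic N-hydroxyl (pKa about 6) is then methylated selectively over the primary alcohol (MeI, K2CO3, DMF, rt) to give 7.

Step 5. Over-reduction with cleavage of the N–O bond, or migration of the double bond toward C5 on the metal, would erase the N-methoxy group or the stereocenter. The fallback sets out from 10 and returns at 11. It replaces metal catalysis by diimide transfer hydrogenation (2-nitrobenzenesulfonyl hydrazide, Et3N, CH2Cl2, rt), a concerted syn delivery of two hydrogens that cannot cleave N–O bonds or isomerise alkenes. It makes no new compound (entry F0).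

Further compounds
F1 | step 4 | 2-(hydroxymethyl)-5-iodo-1,3-dimethoxy-6-methylpyridin-4(1H)-one | Cc1c(I)c(=O)c(OC)c(CO)n1OC
F2 | step 4 | 2-(hydroxymethyl)-1,3-dimethoxy-6-methyl-5-(4,4,5,5-tetramethyl-1,3,2-dioxaborolan-2-yl)pyridin-4(1H)-one | Cc1c(B2OC(C)(C)C(C)(C)O2)c(=O)c(OC)c(CO)n1OC
F3 | step 3 | 1-hydroxy-2-(hydroxymethyl)-3-methoxy-6-methylpyridin-4(1H)-one | Cc1cc(=O)c(OC)c(CO)n1O
F0 | step 5 | none | none
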